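**Retrosynthetic overview**

1. Ring numbering used throughout: C1 (CH, acetonyl), C2 (C=O), C3 (=C, CH2OH), C4 (=CH), C5 (CH2), C6 (quaternary, methyl and side chain), C7 (CH, enol ester arm). The strategy rests on C3–C4, with the one-carbon branch on C3, being a two-carbon insert between C2 and C5; removing it leaves the cyclopentanone ring C2–C1–C7–C6–C5 carrying the three contiguous stereocentres.
2. Late disconnections: cross-metathesis of the C6 allyl group (last), acid unmasking, enol acylation of the C7 acetaldehyde arm, and redox adjustment of the C2/C3 pair of a β-keto ester.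
3. Key disconnection: dienamine ester 21 from pyrrolidine enamine 18 and methyl propiolate by formal [2+2] (C5–C4 and C2–C3 formed) and cyclobutene opening (C2–C5 cleaved).
4. Cyclopentanone 16: C6 by conjugate allylation anti to C7; C1 by trans α′-allylation (then Wacker oxidation and ketalisation); C7 by Johnson–Claisen chirality transfer from (R)-2-methylcyclopent-2-en-1-ol (CBS reduction).
5. Ring order: the five-membered ring is bought; the four-membered ring is closed and opened in step 11, which gives the seven-membered ring; no other ring is built.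

Key step: step 11

Assumption: 3-methylbut-2-enoic anhydride (29) is taken as a purchasable reagent.

**Route**

Step 1
Reactants: 1 2-methylcyclopent-2-en-1-one
Product: 2 (R)-2-methylcyclopent-2-en-1-ol
Conditions: (S)-2-methyl-CBS-oxazaborolidine (10 mol%), BH3·SMe2 (0.7 equiv), THF, −20 °C; MeOH quench
Reagents that add atoms: none
Why: Corey–Bakshi–Shibata reduction, a catalyst-controlled 1,2-hydride transfer in which the methyl-bearing alkenyl side acts as the large group, so the (S)-oxazaborolidine should deliver the (R)-carbinol that later fixes C7.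

Step 2
Reactants: 2 (R)-2-methylcyclopent-2-en-1-ol; 3 triethyl orthoacetate
Product: 5 ethyl 2-[(1R)-2-methylcyclopent-2-en-1-yl]acetate, via mixed ketene acetal 4 (not isolated)
Conditions: MeC(OEt)3 (6 equiv), EtCO2H (5 mol%), 140 °C, EtOH distilled off
Reagents that add atoms: triethyl orthoacetate, CC(OCC)(OCC)OCC
Why: Johnson–Claisen rearrangement; the [3,3] shift is suprafacial in the ring, so the C–O stereocentre is relayed to the new C–C bond at C7 on the face the oxygen occupied.

Step 3
Reactants: 5 ethyl 2-[(1R)-2-methylcyclopent-2-en-1-yl]acetate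
Product: 6 2-[(1R)-2-methylcyclopent-2-en-1-yl]ethan-1-ol
Conditions: LiAlH4 (1 equiv), Et2O, 0 °C
Reagents that add atoms: none
Why: Hydride reduction of the ester to the primary alcohol, which leaves the stereocentre and the trisubstituted alkene untouched.

Step 4
Reactants: 6 2-[(1R)-2-methylcyclopent-2-en-1-yl]ethan-1-ol
Product: 7 tert-butyldimethyl{2-[(1R)-2-methylcyclopent-2-en-1-yl]ethoxy}silane
Conditions: TBSCl (1.2 equiv), imidazole (2 equiv), DMF, rt
Reagents that add atoms: tert-butyldimethylsilyl chloride, CC(C)(C)[Si](C)(C)Cl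
Why: Silyl ether formation protects the arm oxygen for the enolate, copper and enamine chemistry that follows.

Step 5
Reactants: 7 tert-butyldimethyl{2-[(1R)-2-methylcyclopent-2-en-1-yl]ethoxy}silane
Product: 8 (4S)-4-[2-(tert-butyldimethylsilyloxy)ethyl]-3-methylcyclopent-2-en-1-one
Conditions: Rh2(cap)4 (1 mol%, cap = caprolactamate), tert-butyl hydroperoxide (70% aq., 5 equiv), K2CO3 (0.5 equiv), CH2Cl2, rt
Reagents that add atoms: tert-butyl hydroperoxide, CC(C)(C)OO
Why: Radical allylic oxidation (hydrogen abstraction by tert-butylperoxyl, then collapse of the allylic peroxide) should occur at the unhindered ring CH2 next to the alkene CH, as with related 1-methylcycloalkenes, giving the 3-methylcyclopent-2-enone without touching the C7–H centre.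

Step 6
Reactants: 8 (4S)-4-[2-(tert-butyldimethylsilyloxy)ethyl]-3-methylcyclopent-2-en-1-one; 9 allyl bromide
Product: 11 (4S,5S)-4-[2-(tert-butyldimethylsilyloxy)ethyl]-3-methyl-5-(prop-2-en-1-yl)cyclopent-2-en-1-one, via lithium enolate 10 (not isolated)
Conditions: LiN(iPr)2 (LDA, 1.05 equiv), THF, −78 °C; then allyl bromide (1.5 equiv), DMPU, −78 → −30 °C
Reagents that add atoms: allyl bromide, C=CCBr
Why: Kinetic α′-deprotonation of the enone gives the cross-conjugated enolate, and enolate alkylation occurs anti to the neighbouring C7 arm, setting C1 trans to it under substrate control.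

Step 7
Reactants: 11 (4S,5S)-4-[2-(tert-butyldimethylsilyloxy)ethyl]-3-methyl-5-(prop-2-en-1-yl)cyclopent-2-en-1-one
Product: 12 (4S,5S)-4-[2-(tert-butyldimethylsilyloxy)ethyl]-3-methyl-5-(2-oxopropyl)cyclopent-2-en-1-one
Conditions: PdCl2 (10 mol%), CuCl (1 equiv), O2 (1 atm), DMF/H2O 7:1, rt
Reagents that add atoms: water, O
Why: Tsuji–Wacker oxidation turns the terminal alkene of the γ,δ-unsaturated ketone into the methyl ketone by Markovnikov hydroxypalladation, the electron-poor trisubstituted enone alkene being inert.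

Step 8
Reactants: 12 (4S,5S)-4-[2-(tert-butyldimethylsilyloxy)ethyl]-3-methyl-5-(2-oxopropyl)cyclopent-2-en-1-one
Product: 13 (4S,5S)-4-[2-(tert-butyldimethylsilyloxy)ethyl]-3-methyl-5-[(2-methyl-1,3-dioxolan-2-yl)methyl]cyclopent-2-en-1-one
Conditions: 1,2-bis(trimethylsilyloxy)ethane (1.5 equiv), TMSOTf (5 mol%), CH2Cl2, −78 → −20 °C
Reagents that add atoms: 1,2-bis(trimethylsilyloxy)ethane, C[Si](C)(C)OCCO[Si](C)(C)C
Why: Silyl-transfer ketalisation at low temperature selects the saturated methyl ketone over the conjugated ring ketone and avoids acid-induced furan formation from the 1,4-diketone.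

Step 9
Reactants: 13 (4S,5S)-4-[2-(tert-butyldimethylsilyloxy)ethyl]-3-methyl-5-[(2-methyl-1,3-dioxolan-2-yl)methyl]cyclopent-2-en-1-one; 14 allylmagnesium bromide
Product: 16 (2S,3S,4S)-3-[2-(tert-butyldimethylsilyloxy)ethyl]-4-methyl-2-[(2-methyl-1,3-dioxolan-2-yl)methyl]-4-(prop-2-en-1-yl)cyclopentan-1-one, via trimethylsilyl enol ether 15 (not isolated)
Conditions: allylmagnesium bromide (1.5 equiv), CuBr·SMe2 (1.5 equiv), LiCl (1.5 equiv), TMSCl (3 equiv), THF, −78 °C; then K2CO3, MeOH, 0 °C
Reagents that add atoms: allylmagnesium bromide, C=CC[Mg]Br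
Why: TMSCl-accelerated conjugate addition of an allylcopper reagent creates the quaternary C6 with approach anti to the adjacent C7 arm (allyl trans, methyl cis to the arm), and these neutral copper conditions spare the dioxolane that a TiCl4-mediated Sakurai allylation would open.

Step 10
Reactants: 16 (2S,3S,4S)-3-[2-(tert-butyldimethylsilyloxy)ethyl]-4-methyl-2-[(2-methyl-1,3-dioxolan-2-yl)methyl]-4-(prop-2-en-1-yl)cyclopentan-1-one; 17 pyrrolidine
Product: 18 pyrrolidine enamine of 16 with the double bond C2=C5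
Conditions: pyrrolidine (5 equiv), p-TsOH·H2O (5 mol%), toluene, reflux, Dean–Stark; used crude
Reagents that add atoms: pyrrolidine, C1CCNC1
Why: Enamine condensation in which A(1,3) strain disfavours the tetrasubstituted isomer toward C1, so the double bond forms toward C5, while C1 remains trans to C7 as the thermodynamically preferred arrangement.

Step 11
Reactants: 18 pyrrolidine enamine of 16 with the double bond C2=C5; 19 methyl propiolate
Product: 21 methyl 2-(pyrrolidin-1-yl)cyclohepta-1,6-diene-1-carboxylate bearing the C1 and C6 and C7 substituents (overview numbering: N on C2 and C2=C3 and CO2Me on C3 and C4=C5), via aminocyclobutene 20 (not isolated)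
Conditions: methyl propiolate (1.3 equiv), toluene, 0 °C → rt, then 60 °C
Reagents that add atoms: methyl propiolate, C#CC(=O)OC
Why: The enamine β-carbon C5 adds to the unsubstituted terminus of methyl propiolate to give an iminium/allenolate zwitterion, whose ester-bearing carbon then bonds to the iminium carbon C2, so the four-membered ring closes stepwise in a polar formal [2+2] to aminocyclobutene 20. The closest known reaction is the two-carbon ring enlargement of cyclic ketone enamines with acetylenic esters. The push–pull cyclobutene then opens by cleavage of the old C2–C5 bond (ring opening assisted by the nitrogen lone pair and the ester), which converts the bicyclo[3.2.0]heptene into the seven-membered ring with C2=C3 and C4=C5. The two transient centres at C2 and C5 become sp2, so no stereocentre is created and C1, C6 and C7 are not touched. Regioselectivity rests on the enamine being the C2=C5 isomer (step 10) and on the polarity match between nucleophilic C5 and the electrophilic alkyne CH. An aprotic, non-polar solvent keeps the zwitterion from proton transfer to the open-chain Michael adduct.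

Step 12
Reactants: 21 methyl 2-(pyrrolidin-1-yl)cyclohepta-1,6-diene-1-carboxylate bearing the C1 and C6 and C7 substituents
Product: 22 β-keto ester (C2 ketone, CO2Me on C3, C4=C5 alkene; C3 epimers and enol form in equilibrium)
Conditions: AcOH/NaOAc buffer (pH ≈ 5), THF/H2O, rt → 40 °C
Reagents that add atoms: water, O
Why: Enamine hydrolysis by C3-protonation and iminium cleavage gives the β-keto ester at a pH that spares the dioxolane and the silyl ether; it is placed before any hydride step because a C2 enamine next to a C3 carbinol would expel the oxygen like a vinylogous carbinolamine and lead to the 2-methylene ketone.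

Step 13
Reactants: 22 β-keto ester
Product: 23 1,3-diol (C2–OH and C3–CH2OH, C4=C5 alkene; diastereomer mixture at C2 and C3)
Conditions: LiBH4 (4 equiv), THF/MeOH, 0 °C → rt
Reagents that add atoms: none
Why: Borohydride reduction of a β-keto ester, in which the ketone is reduced first and the resulting alkoxide assists reduction of the ester; both new centres are erased later.

Step 14
Reactants: 23 1,3-diol
Product: 24 primary 4-methoxytrityl ether of 23 (C2–OH free)
Conditions: 4-methoxytrityl chloride (1.2 equiv), Et3N, DMAP (cat.), CH2Cl2, 0 °C → rt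
Reagents that add atoms: 4-methoxytrityl chloride, COc1ccc(cc1)C(Cl)(c1ccccc1)c1ccccc1
Why: Tritylation is highly selective for the primary hydroxyl over the hindered secondary C2–OH, and the ether is stable to base, fluoride and oxidants yet leaves under the final mild acid.

Step 15
Reactants: 24 primary 4-methoxytrityl ether of 23
Product: 26 2-[(4-methoxytrityloxy)methyl]cyclohept-2-enone (C2 ketone conjugated with C3=C4), via β,γ-unsaturated ketone 25 (not isolated)
Conditions: Dess–Martin periodinane (1.5 equiv), NaHCO3, CH2Cl2, 0 °C → rt; then DBU (0.2 equiv), CH2Cl2, 0 °C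
Reagents that add atoms: none
Why: Dess–Martin oxidation gives the β,γ-unsaturated ketone, whose doubly activated C3–H is removed by DBU so that reprotonation at C5 moves the alkene into conjugation (base-mediated alkene isomerisation), fixing the C3=C4 position of the target.

Step 16
Reactants: 26 2-[(4-methoxytrityloxy)methyl]cyclohept-2-enone
Product: 27 primary alcohol on the C7 arm (C7–CH2CH2OH)
Conditions: TBAF (1.5 equiv), AcOH (1.5 equiv), THF, 0 °C → rt
Reagents that add atoms: none
Why: Fluoride desilylation of the primary TBS ether, buffered with AcOH so that the base-sensitive C1 centre and the trityl ether stay intact.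

Step 17
Reactants: 27 primary alcohol on the C7 arm
Product: 28 aldehyde (C7–CH2CHO)
Conditions: Dess–Martin periodinane (1.3 equiv), NaHCO3, CH2Cl2, 0 °C → rt
Reagents that add atoms: none
Why: Dess–Martin oxidation of the only free hydroxyl to the aldehyde, with the C3 carbinol tritylated and the methyl ketone still ketalised.

Step 18
Reactants: 28 aldehyde; 29 3-methylbut-2-enoic anhydride
Product: 30 (E)-enol 3-methylbut-2-enoate of 28 (C7–CH=CH–O–CO–CH=CMe2)
Conditions: 3-methylbut-2-enoic anhydride (3 equiv), Et3N (4 equiv), DMAP (0.3 equiv), CH2Cl2, rt → 40 °C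
Reagents that add atoms: 3-methylbut-2-enoic anhydride, CC(C)=CC(=O)OC(=O)C=C(C)C
Why: Enol acylation of the aldehyde (amine-mediated enolisation and DMAP acyl transfer) is selective for the aldehyde over the ketone, reversible acyl transfer through DMAP should favour the (E)-isomer with the bulky ring carbon trans to the acyloxy group, and the ketal prevents aldol closure between the aldehyde and the acetonyl group.

Step 19
Reactants: 30 (E)-enol 3-methylbut-2-enoate of 28
Product: 31 allyl precursor of the target (free C3–CH2OH and free acetonyl ketone, C6 allyl)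
Conditions: AcOH/THF/H2O 3:1:1, 30 °C
Reagents that add atoms: water, O
Why: Mild aqueous acid hydrolyses the ketone dioxolane (acetal hydrolysis) and ionises the 4-methoxytrityl ether (SN1 detritylation) much faster than it attacks the enol ester.

Step 20
Reactants: 31 allyl precursor of the target; 32 2-methylbut-3-en-2-ol
Product: 33 (E)-2-[(1S,2S,7S)-4-(hydroxymethyl)-7-[(E)-4-hydroxy-4-methylpent-2-en-1-yl]-7-methyl-3-oxo-2-(2-oxopropyl)cyclohept-4-en-1-yl]ethenyl 3-methylbut-2-enoate
Conditions: 2-methylbut-3-en-2-ol (10 equiv), second-generation Hoveyda–Grubbs catalyst [RuCl2(H2IMes)(=CH-C6H4-2-OiPr)] (5 mol%), CH2Cl2, 40 °C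
Reagents that add atoms: 2-methylbut-3-en-2-ol, CC(C)(O)C=C
Why: Olefin cross-metathesis of the unhindered allyl group with the slowly homodimerising tertiary allylic alcohol should give the (E)-alkene, the enone, senecioate and enol ester alkenes being poor substrates; placing it last keeps the acid-sensitive tertiary allylic alcohol out of every earlier step.

**Compound list**

1 | 2-methylcyclopent-2-en-1-one | CC1=CCCC1=O | starting material
2 | (R)-2-methylcyclopent-2-en-1-ol | O[C@H]1C(C)=CCC1 | intermediate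
3 | triethyl orthoacetate | CC(OCC)(OCC)OCC | starting material
4 | 1-ethoxy-1-{[(1R)-2-methylcyclopent-2-en-1-yl]oxy}ethene (mixed ketene acetal) | C=C(OCC)O[C@H]1C(C)=CCC1 | intermediate
5 | ethyl 2-[(1R)-2-methylcyclopent-2-en-1-yl]acetate | C1CC=C(C)[C@H]1CC(=O)OCC | intermediate
6 | 2-[(1R)-2-methylcyclopent-2-en-1-yl]ethan-1-ol | C1CC=C(C)[C@H]1CCO | intermediate
7 | tert-butyldimethyl{2-[(1R)-2-methylcyclopent-2-en-1-yl]ethoxy}silane | C1CC=C(C)[C@H]1CCO[Si](C)(C)C(C)(C)C | intermediate
8 | (4S)-4-[2-(tert-butyldimethylsilyloxy)ethyl]-3-methylcyclopent-2-en-1-one | C1C(=O)C=C(C)[C@H]1CCO[Si](C)(C)C(C)(C)C | intermediate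
9 | allyl bromide (3-bromoprop-1-ene) | C=CCBr | starting material
10 | lithium (3S)-3-[2-(tert-butyldimethylsilyloxy)ethyl]-4-methylcyclopenta-1,4-dien-1-olate (α′-enolate of 8) | [Li]OC1=C[C@H](CCO[Si](C)(C)C(C)(C)C)C(C)=C1 | intermediate
11 | (4S,5S)-4-[2-(tert-butyldimethylsilyloxy)ethyl]-3-methyl-5-(prop-2-en-1-yl)cyclopent-2-en-1-one (4,5-trans) | C=CC[C@@H]1C(=O)C=C(C)[C@H]1CCO[Si](C)(C)C(C)(C)C | intermediate
12 | (4S,5S)-4-[2-(tert-butyldimethylsilyloxy)ethyl]-3-methyl-5-(2-oxopropyl)cyclopent-2-en-1-one | CC(=O)C[C@@H]1C(=O)C=C(C)[C@H]1CCO[Si](C)(C)C(C)(C)C | intermediate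
13 | (4S,5S)-4-[2-(tert-butyldimethylsilyloxy)ethyl]-3-methyl-5-[(2-methyl-1,3-dioxolan-2-yl)methyl]cyclopent-2-en-1-one | CC1(OCCO1)C[C@@H]2C(=O)C=C(C)[C@H]2CCO[Si](C)(C)C(C)(C)C | intermediate
14 | allylmagnesium bromide | C=CC[Mg]Br | starting material
15 | trimethylsilyl enol ether of 16 (C2=C5): 3-methyl-3-(prop-2-en-1-yl)-4-[2-(tert-butyldimethylsilyloxy)ethyl]-5-[(2-methyl-1,3-dioxolan-2-yl)methyl]-1-(trimethylsilyloxy)cyclopent-1-ene, substituent configuration as in 16 | CC1(OCCO1)C[C@@H]2C(O[Si](C)(C)C)=C[C@](C)(CC=C)[C@H]2CCO[Si](C)(C)C(C)(C)C | intermediate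
16 | (2S,3S,4S)-3-[2-(tert-butyldimethylsilyloxy)ethyl]-4-methyl-2-[(2-methyl-1,3-dioxolan-2-yl)methyl]-4-(prop-2-en-1-yl)cyclopentan-1-one (side chain on C1 trans to the C7 arm, allyl trans and methyl cis to the arm) | CC1(OCCO1)C[C@@H]2C(=O)C[C@](C)(CC=C)[C@H]2CCO[Si](C)(C)C(C)(C)C | intermediate
17 | pyrrolidine | C1CCNC1 | starting material
18 | pyrrolidine enamine of 16, double bond C2=C5: 1-{3-methyl-3-(prop-2-en-1-yl)-4-[2-(tert-butyldimethylsilyloxy)ethyl]-5-[(2-methyl-1,3-dioxolan-2-yl)methyl]cyclopent-1-en-1-yl}pyrrolidine, configuration as in 16 | CC1(OCCO1)C[C@@H]2C(N3CCCC3)=C[C@](C)(CC=C)[C@H]2CCO[Si](C)(C)C(C)(C)C | intermediate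
19 | methyl propiolate | C#CC(=O)OC | starting material
20 | methyl 1-(pyrrolidin-1-yl)bicyclo[3.2.0]hept-6-ene-7-carboxylate carrying 2-[(2-methyl-1,3-dioxolan-2-yl)methyl], 3-[2-(tert-butyldimethylsilyloxy)ethyl], 4-methyl and 4-allyl (cis-fused aminocyclobutene; ring-fusion centres transient, other centres as in 16) | CC1(OCCO1)C[C@@H]2C3(N4CCCC4)C(C(=O)OC)=CC3[C@](C)(CC=C)[C@H]2CCO[Si](C)(C)C(C)(C)C | intermediate
21 | methyl 2-(pyrrolidin-1-yl)cyclohepta-1,6-diene-1-carboxylate carrying 3-[(2-methyl-1,3-dioxolan-2-yl)methyl], 4-[2-(tert-butyldimethylsilyloxy)ethyl], 5-methyl and 5-allyl (overview numbering: N on C2, C2=C3, CO2Me on C3, C4=C5; C1, C6, C7 as in the target) | CC1(OCCO1)C[C@@H]2C(N3CCCC3)=C(C(=O)OC)C=C[C@](C)(CC=C)[C@H]2CCO[Si](C)(C)C(C)(C)C | intermediate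
22 | β-keto ester from 21: C2 ketone, C3–H bearing CO2Me, C4=C5 alkene (C3 epimers and enol form); C1, C6, C7 as in the target | CC1(OCCO1)C[C@@H]2C(=O)C(C(=O)OC)C=C[C@](C)(CC=C)[C@H]2CCO[Si](C)(C)C(C)(C)C | intermediate
23 | 1,3-diol from 22: C2–OH, C3–CH2OH, C4=C5 alkene (mixture at C2 and C3); C1, C6, C7 as in the target | CC1(OCCO1)C[C@@H]2C(O)C(CO)C=C[C@](C)(CC=C)[C@H]2CCO[Si](C)(C)C(C)(C)C | intermediate
24 | 23 with the primary hydroxyl as its (4-methoxyphenyl)diphenylmethyl ether, C2–OH free | CC1(OCCO1)C[C@@H]2C(O)C(COC(c3ccccc3)(c3ccccc3)c3ccc(OC)cc3)C=C[C@](C)(CC=C)[C@H]2CCO[Si](C)(C)C(C)(C)C | intermediate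
25 | β,γ-unsaturated ketone: C2 ketone, C3–H bearing CH2O(4-methoxytrityl), C4=C5 alkene | CC1(OCCO1)C[C@@H]2C(=O)C(COC(c3ccccc3)(c3ccccc3)c3ccc(OC)cc3)C=C[C@](C)(CC=C)[C@H]2CCO[Si](C)(C)C(C)(C)C | intermediate
26 | conjugated enone: C2 ketone, C3=C4 with CH2O(4-methoxytrityl) on C3, C5 H2; C1 dioxolanylmethyl, C6 methyl and allyl, C7 CH2CH2OTBS | CC1(OCCO1)C[C@@H]2C(=O)C(COC(c3ccccc3)(c3ccccc3)c3ccc(OC)cc3)=CC[C@](C)(CC=C)[C@H]2CCO[Si](C)(C)C(C)(C)C | intermediate
27 | 26 with the C7 arm as CH2CH2OH | CC1(OCCO1)C[C@@H]2C(=O)C(COC(c3ccccc3)(c3ccccc3)c3ccc(OC)cc3)=CC[C@](C)(CC=C)[C@H]2CCO | intermediate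
28 | 26 with the C7 arm as CH2CHO | CC1(OCCO1)C[C@@H]2C(=O)C(COC(c3ccccc3)(c3ccccc3)c3ccc(OC)cc3)=CC[C@](C)(CC=C)[C@H]2CC=O | intermediate
29 | 3-methylbut-2-enoic anhydride (senecioic anhydride) | CC(C)=CC(=O)OC(=O)C=C(C)C | starting material
30 | 26 with the C7 arm as (E)-CH=CH–O–CO–CH=C(CH3)2 | CC1(OCCO1)C[C@@H]2C(=O)C(COC(c3ccccc3)(c3ccccc3)c3ccc(OC)cc3)=CC[C@](C)(CC=C)[C@H]2/C=C/OC(=O)C=C(C)C | intermediate
31 | (E)-2-[(1S,2S,7S)-4-(hydroxymethyl)-7-methyl-3-oxo-2-(2-oxopropyl)-7-(prop-2-en-1-yl)cyclohept-4-en-1-yl]ethenyl 3-methylbut-2-enoate | CC(=O)C[C@@H]1C(=O)C(CO)=CC[C@](C)(CC=C)[C@H]1/C=C/OC(=O)C=C(C)C | intermediate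
32 | 2-methylbut-3-en-2-ol | CC(C)(O)C=C | starting material
33 | (E)-2-[(1S,2S,7S)-4-(hydroxymethyl)-7-[(E)-4-hydroxy-4-methylpent-2-en-1-yl]-7-methyl-3-oxo-2-(2-oxopropyl)cyclohept-4-en-1-yl]ethenyl 3-methylbut-2-enoate | CC(=O)C[C@@H]1C(=O)C(CO)=CC[C@](C)(C/C=C/C(C)(C)O)[C@H]1/C=C/OC(=O)C=C(C)C | target

**Step count and risks**

Total step count: 20. Longest linear sequence: 20 steps (fully linear from 1).

The three steps most likely to fail:

Step 11 (key step). The enamine carbon C5 sits next to the quaternary C6, so C–C bond formation may be slow. Proton transfer could then divert the zwitterion to the open-chain Michael adduct, or the propiolate could oligomerise. Fallback: the same two bonds are made on a silyl enol ether. Ketone 16 is deprotonated kinetically at the C5 methylene (LDA, THF, −78 °C) and silylated with TBSCl to the tert-butyldimethylsilyl enol ether F1. The known acid-promoted stepwise [2+2] cycloaddition of silyl enol ethers with propiolate esters (methyl propiolate 19, catalytic Tf2NH, CH2Cl2, −78 °C) then gives the 1-silyloxybicyclo[3.2.0]hept-6-ene-7-carboxylate F2. Warming opens this donor–acceptor cyclobutene to the 2-silyloxy diene ester F3. K2CO3 in MeOH cleaves the enol silyl ether but not the alkyl silyl ether and returns the route at keto ester 22.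

Step 9. The allyl nucleophile may add 1,2 to the carbonyl or react incompletely at the β,β-disubstituted enone carbon flanked by C7, and facial selectivity may erode. Fallback: the quaternary centre is made before the ketal exists. Enone 8 is allylated under Hosomi–Sakurai conditions (allyltrimethylsilane, TiCl4, CH2Cl2, −78 °C, anti to the C7 arm) to (3S,4S)-4-[2-(tert-butyldimethylsilyloxy)ethyl]-3-methyl-3-(prop-2-en-1-yl)cyclopentan-1-one F4. Kinetic enolisation with LDA toward the less hindered C1 methylene, away from the quaternary carbon, and alkylation with propargyl bromide give the (2S,3S,4S)-2-(prop-2-yn-1-yl) ketone F5, trans to the arm. Gold-catalysed Markovnikov hydration of the terminal alkyne (Ph3PAuNTf2, aqueous dioxane) gives the (2S,3S,4S)-2-(2-oxopropyl) ketone F6. Low-temperature ketalisation of the methyl ketone as in step 8 returns the route at ketone 16.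

Step 18. Enol geometry may be poorly controlled, and C-acylation, aldolisation of the aldehyde or deconjugation of the senecioyl unit may compete. Fallback: the enol geometry is set and purified before acylation. Aldehyde 28 is silylated (TBSCl, NaI, Et3N, MeCN) to its tert-butyldimethylsilyl enol ethers, from which the (E)-silyl enol ether F7 is separated; the (Z)-isomer is hydrolysed back to 28 and recycled. Fluoride-triggered O-acylation of F7 with 3-methylbut-2-enoyl fluoride (catalytic TBAF, THF, −78 °C), a known stereoretentive conversion of silyl enol ethers into enol esters, returns the route at enol ester 30.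

Further compounds
F1 | step 11 | tert-butyldimethylsilyl enol ether of 16 (C2=C5), substituent configuration as in 16 | CC1(OCCO1)C[C@@H]2C(O[Si](C)(C)C(C)(C)C)=C[C@](C)(CC=C)[C@H]2CCO[Si](C)(C)C(C)(C)C
F2 | step 11 | methyl 1-(tert-butyldimethylsilyloxy)bicyclo[3.2.0]hept-6-ene-7-carboxylate carrying the substituents of 20 (cis-fused) | CC1(OCCO1)C[C@@H]2C3(O[Si](C)(C)C(C)(C)C)C(C(=O)OC)=CC3[C@](C)(CC=C)[C@H]2CCO[Si](C)(C)C(C)(C)C
F3 | step 11 | methyl 2-(tert-butyldimethylsilyloxy)cyclohepta-1,6-diene-1-carboxylate carrying the substituents of 21 | CC1(OCCO1)C[C@@H]2C(O[Si](C)(C)C(C)(C)C)=C(C(=O)OC)C=C[C@](C)(CC=C)[C@H]2CCO[Si](C)(C)C(C)(C)C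
F4 | step 9 | (3S,4S)-4-[2-(tert-butyldimethylsilyloxy)ethyl]-3-methyl-3-(prop-2-en-1-yl)cyclopentan-1-one | C1C(=O)C[C@](C)(CC=C)[C@H]1CCO[Si](C)(C)C(C)(C)C
F5 | step 9 | (2S,3S,4S)-3-[2-(tert-butyldimethylsilyloxy)ethyl]-4-methyl-4-(prop-2-en-1-yl)-2-(prop-2-yn-1-yl)cyclopentan-1-one | C#CC[C@@H]1C(=O)C[C@](C)(CC=C)[C@H]1CCO[Si](C)(C)C(C)(C)C
F6 | step 9 | (2S,3S,4S)-3-[2-(tert-butyldimethylsilyloxy)ethyl]-4-methyl-2-(2-oxopropyl)-4-(prop-2-en-1-yl)cyclopentan-1-one | CC(=O)C[C@@H]1C(=O)C[C@](C)(CC=C)[C@H]1CCO[Si](C)(C)C(C)(C)C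
F7 | step 18 | 26 with the C7 arm as (E)-CH=CH–OSi(CH3)2C(CH3)3 | CC1(OCCO1)C[C@@H]2C(=O)C(COC(c3ccccc3)(c3ccccc3)c3ccc(OC)cc3)=CC[C@](C)(CC=C)[C@H]2/C=C/O[Si](C)(C)C(C)(C)C
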